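**Assumption:** the target is drawn as the free bis(hydrogen sulfate). The route reaches it as a salt that is protonated in the last work-up; the acid form is labile and would be stored as the salt.
Ring A is numbered as in carotenoids: C1 (gem-dimethyl), C2, C3 (OH), C4 (OSO3H), C5 (methyl), C6 (bears C7).

## Retrosynthetic overview

- The C40 skeleton is cut at C10–C11 and C10'–C11' (double Suzuki coupling) into two identical dienyl iodides and a pentaenyl bis(boronate) made from the C10 dialdehyde.
- The route rests on one feature of ring A: O3 and C7 (on C6) are cis-1,4, so an O3–C7 bond can bridge C3 and C6 as a 2-oxabicyclo[2.2.2]octane and be cut later at C7–O.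
- While the bridge holds O3, the C4–OH and C5–H are added to the C4=C5 alkene from the face of the lactone bridge, and O4 alone is tagged (TES) for sulfation.
- The bridge comes from one hetero-Diels–Alder reaction of 2,6,6-trimethylcyclohexa-1,3-diene with ethyl glyoxylate (C6–C7 and C3–O bonds); the ester carbon is then excised oxidatively to leave C7 as a lactone carbonyl.
- Ring order: carbocycle A is bought with the enone; the dihydropyran bridge ring is the only ring formed (step 3) and is opened again in steps 8 and 9.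

Key step: step 3

## Route

Step 1
Reactants: 1 2,4,4-trimethylcyclohex-2-en-1-one
Product: 2 N'-[(1E)-2,4,4-trimethylcyclohex-2-en-1-ylidene]-4-methylbenzenesulfonohydrazide
Conditions: TsNHNH2 (1.05 equiv), EtOH, cat. HCl, 60 °C, then 0 °C (crystallisation)
Reagents that add atoms: p-toluenesulfonohydrazide, Cc1ccc(cc1)S(=O)(=O)NN
Why: Hydrazone condensation of an enone; the NHTs group should settle anti to the methyl-bearing vinyl carbon, that is syn to the C6 methylene that must be deprotonated in step 2.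

Step 2
Reactants: 2 tosylhydrazone
Product: 4 2,6,6-trimethylcyclohexa-1,3-diene, via vinyllithium 3 (not isolated)
Conditions: MeLi (2.3 equiv), Et2O, 0 → 20 °C; H2O; careful distillation of the volatile diene
Reagents that add atoms: none
Why: Shapiro reaction of an enone tosylhydrazone: the second deprotonation can only occur at the syn α'-methylene (the γ-carbon is quaternary), and loss of sulfinate and N2 gives the vinyllithium, which is protonated to the 1,3-diene with the new double bond toward the former CH2.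

Step 3
Reactants: 4 2,6,6-trimethylcyclohexa-1,3-diene; 5 ethyl glyoxylate (monomer, freshly distilled from the commercial toluene solution)
Product: 6 ethyl (1R,3S,4S)-5,8,8-trimethyl-2-oxabicyclo[2.2.2]oct-5-ene-3-carboxylate (endo ester)
Conditions: Cu(OTf)2 (10 mol%), 2,2'-(propane-2,2-diyl)bis[(4S)-4-tert-butyl-4,5-dihydrooxazole] (11 mol%), 5 (2 equiv), CH2Cl2, −20 → 20 °C
Reagents that add atoms: none
Why: Glyoxylate bound through both carbonyl oxygens to the Cu(OTf)2–bis(oxazoline) complex should add to the s-cis-locked diene in an asynchronous concerted [4+2] cycloaddition, the closest known reaction type being the copper–bis(oxazoline)-catalysed hetero-Diels–Alder reaction of cyclohexa-1,3-dienes with glyoxylate esters. The formyl carbon bonds first to C6 because the developing positive charge then sits on the methyl-bearing C5, and the carbonyl oxygen closes on C3; the one new ring, the 3,6-dihydro-2H-pyran (O, C7, C6, C5, C4, C3), is thus closed by cycloaddition, suprafacially on the diene, which forces O3 and C7 cis and gives the 2-oxabicyclo[2.2.2]octene. C6 and C3 are set together by the enantiotopic diene face that the tert-butyl groups of the (S,S) ligand leave open toward the si face of the bound aldehyde (the (R,R) ligand would be used if the opposite sense were found), and the temporary C7 centre by endo approach. Endo approach is reinforced by the substrate, because only the formyl hydrogen, not the ester, can sit beside the C1 methyl that flanks C6. The step needs C6-over-C3 regiochemistry, which the C5 methyl must secure against the neopentyl hindrance at C6, and cycloaddition over the carbonyl-ene reaction of the C5 methyl, which the cisoid ring diene and two-point binding of glyoxylate favour.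

Step 4
Reactants: 6 bicyclic ester
Product: 7 (1R,3S,4S)-5,8,8-trimethyl-2-oxabicyclo[2.2.2]oct-5-ene-3-carboxylic acid
Conditions: LiOH·H2O (1.5 equiv), THF/H2O, 0 → 20 °C; cold 0.5 M HCl to pH 4, immediate extraction
Reagents that add atoms: lithium hydroxide, [Li+].[OH-]
Why: Ester saponification; the bridgeheads cannot epimerise, the C7 centre is temporary, and the work-up is kept cold and only weakly acidic because the bridging ether is allylic and ionisable.

Step 5
Reactants: 7 bicyclic acid
Product: 9 (1R,4S)-5,8,8-trimethyl-2-oxabicyclo[2.2.2]oct-5-en-3-one, via dilithium hydroperoxy carboxylate 8 (not isolated)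
Conditions: LDA (2.3 equiv), THF, −78 → 0 °C; O2, −78 °C; AcOH (2.5 equiv), −78 → 20 °C
Reagents that add atoms: dioxygen, O=O
Why: Oxidative decarboxylation by oxygenation of a carboxylic acid dianion: the enediolate takes up O2 at C7, and the α-alkoxy α-hydroperoxy acid fragments on protonation to CO2, water and the lactone carbonyl, with no cationic or open-chain aldehyde stage that could ionise the allylic ether or conjugate the alkene; the bridgehead C6–H cannot enolise.

Step 6
Reactants: 9 unsaturated lactone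
Product: 11 (1R,4R,5R,6S)-6-hydroxy-5,8,8-trimethyl-2-oxabicyclo[2.2.2]octan-3-one, via alkylborane 10 (not isolated)
Conditions: BH3·THF (1.1 equiv), THF, −10 → 0 °C; then 30% H2O2, pH 7 phosphate buffer, 0 °C
Reagents that add atoms: hydrogen peroxide, OO
Why: Hydroboration–oxidation: boron goes to the less substituted C4 and hydrogen to C5 in a syn addition from the face of the flat lactone bridge (the other face carries a C1 methyl over C5), which sets C4–O cis to O3 and the C5 methyl trans to C7, and buffered oxidation proceeds with retention while sparing the lactone.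

Step 7
Reactants: 11 hydroxy lactone
Product: 12 (1R,4R,5R,6S)-5,8,8-trimethyl-6-[(triethylsilyl)oxy]-2-oxabicyclo[2.2.2]octan-3-one
Conditions: TESCl (1.3 equiv), imidazole, cat. DMAP, DMF, 20 °C
Reagents that add atoms: chlorotriethylsilane, CC[Si](Cl)(CC)CC
Why: Silylation of the only free hydroxyl; O3 is still tied up in the lactone, so the TES group marks O4 and no other oxygen.

Step 8
Reactants: 12 TES lactone
Product: 13 (1R,4R,5R,6S)-5,8,8-trimethyl-6-[(triethylsilyl)oxy]-2-oxabicyclo[2.2.2]octan-3-ol (both C3 epimers, in equilibrium with the cis-hydroxy aldehyde)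
Conditions: i-Bu2AlH (1.05 equiv), CH2Cl2, −78 °C; Rochelle salt work-up; used crude
Reagents that add atoms: none
Why: Partial reduction of a lactone to the lactol with i-Bu2AlH, which stops at the aluminium hemiacetal at −78 °C and leaves the silyl ether untouched.

Step 9
Reactants: 13 lactol; 14 1-(triphenylphosphoranylidene)propan-2-one
Product: 15 (3E)-4-[(1R,4R,5S,6R)-4-hydroxy-2,2,6-trimethyl-5-[(triethylsilyl)oxy]cyclohexyl]but-3-en-2-one
Conditions: 14 (3 equiv), toluene, 90 °C
Reagents that add atoms: none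
Why: Wittig reaction of a stabilised ylide with the open hydroxy-aldehyde tautomer, which cuts the bridge at C7–O, frees O3–H and gives the E enone; C6 should hold its configuration because the equatorial side chain trans to the C5 methyl is also the more stable epimer.

Step 10
Reactants: 15 hydroxy enone
Product: 16 (3E)-4-[(1R,4R,5S,6R)-4-[(tert-butyldimethylsilyl)oxy]-2,2,6-trimethyl-5-[(triethylsilyl)oxy]cyclohexyl]but-3-en-2-one
Conditions: TBSOTf (1.3 equiv), 2,6-lutidine, CH2Cl2, −78 °C
Reagents that add atoms: tert-butyldimethylsilyl triflate, CC(C)(C)[Si](C)(C)OS(=O)(=O)C(F)(F)F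
Why: Silylation of the hindered axial O3–H with a silyl triflate at low temperature, where the alcohol reacts faster than the methyl ketone enolises, giving a TBS ether that will outlast the O4 TES ether.

Step 11
Reactants: 16 bis-silyl enone
Product: 18 (1E)-1-[(1R,4R,5S,6R)-4-[(tert-butyldimethylsilyl)oxy]-2,2,6-trimethyl-5-[(triethylsilyl)oxy]cyclohexyl]but-1-en-3-yne, via enol phosphate 17 (not isolated)
Conditions: LDA (1.1 equiv), THF, −78 °C; ClP(O)(OEt)2; LDA (2.3 equiv), −78 → 20 °C; H2O
Reagents that add atoms: none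
Why: Negishi conversion of a methyl ketone into a terminal alkyne: the kinetic enolate of the methyl group is trapped as the enol phosphate, and LDA eliminates diethyl phosphate to the acetylide, as established for ionone-type enones.

Step 12
Reactants: 18 enyne
Product: 20 (1E,3E)-1-iodo-2-methyl-4-[(1R,4R,5S,6R)-4-[(tert-butyldimethylsilyl)oxy]-2,2,6-trimethyl-5-[(triethylsilyl)oxy]cyclohexyl]buta-1,3-diene, via alkenylalane 19 (not isolated)
Conditions: AlMe3 (3 equiv), Cp2ZrCl2 (0.3 equiv), CH2Cl2, 0 → 20 °C; I2, THF, −30 → 0 °C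
Reagents that add atoms: trimethylaluminium, C[Al](C)C; iodine, II
Why: Zirconium-catalysed Negishi carboalumination adds methyl and aluminium syn across the alkyne with methyl on the internal carbon (C9), and iodinolysis with retention gives the E C9=C10 iodide.

Step 13
Reactants: 20 bis-silyl dienyl iodide
Product: 21 (1E,3E)-1-iodo-2-methyl-4-[(1R,4R,5S,6R)-4-[(tert-butyldimethylsilyl)oxy]-5-hydroxy-2,2,6-trimethylcyclohexyl]buta-1,3-diene
Conditions: PPTS (0.2 equiv), MeOH/CH2Cl2, 0 → 20 °C
Reagents that add atoms: none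
Why: Acid-catalysed methanolysis removes the TES ether far faster than the hindered secondary TBS ether, so O4–H alone is freed and no base is present to move the silyl group.

Step 14
Reactants: 21 O4 alcohol
Product: 23 tetrabutylammonium (1S,2R,3R,6R)-6-[(tert-butyldimethylsilyl)oxy]-3-[(1E,3E)-4-iodo-3-methylbuta-1,3-dien-1-yl]-2,4,4-trimethylcyclohexyl sulfate, via pyridinium sulfate 22 (not isolated)
Conditions: SO3·pyridine (5 equiv), pyridine, 20–40 °C; then aq. Bu4NOH (1 equiv), extraction into CH2Cl2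
Reagents that add atoms: sulfur trioxide–pyridine complex, [O-]S(=O)(=O)[n+]1ccccc1; tetrabutylammonium hydroxide, CCCC[N+](CCCC)(CCCC)CCCC.[OH-]
Why: O-sulfation of an alcohol with SO3·pyridine can only reach O4 because O3 is silylated, and ion pairing with tetrabutylammonium gives a salt that can be handled in organic solvents.

Step 15
Reactants: 23 silylated sulfate
Product: 24 tetrabutylammonium (1S,2R,3R,6R)-6-hydroxy-3-[(1E,3E)-4-iodo-3-methylbuta-1,3-dien-1-yl]-2,4,4-trimethylcyclohexyl sulfate
Conditions: Bu4NF (2 equiv), THF, 20–40 °C, dark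
Reagents that add atoms: none
Why: Fluoride desilylation frees O3–H while the sulfate monoester anion is inert to fluoride and base, and the cis O3/O4 arrangement rules out displacement of sulfate to an epoxide.

Step 16
Reactants: 25 (2E,4E,6E)-2,7-dimethylocta-2,4,6-trienedial
Product: 26 2,2'-[(1E,3E,5E,7E,9E)-3,8-dimethyldeca-1,3,5,7,9-pentaene-1,10-diyl]bis(4,4,5,5-tetramethyl-1,3,2-dioxaborolane)
Conditions: Cl2CHBpin (4 equiv), CrCl2 (16 equiv), LiI (8 equiv), THF, 20 °C, dark
Reagents that add atoms: 2-(dichloromethyl)-4,4,5,5-tetramethyl-1,3,2-dioxaborolane, CC1(C)OB(OC1(C)C)C(Cl)Cl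
Why: Takai–Utimoto boryl olefination: the gem-dichromium reagent formed from the dihalomethylboronate adds to each aldehyde and eliminates to the E alkenylboronate, which extends the triene by C11 and C11' without touching the existing double bonds.

Step 17
Reactants: 24 sulfated dienyl iodide (2.2 equiv); 26 pentaenyl bis(boronate)
Product: 28 (3R,3'R,4S,4'S,5R,5'R,6R,6'R)-5,6,5',6'-tetrahydro-β,β-carotene-3,3',4,4'-tetrol 4,4'-bis(hydrogen sulfate), via bis(tetrabutylammonium) salt 27 (not isolated)
Conditions: Pd(OAc)2 (5 mol%), SPhos (10 mol%), aq. K3PO4, THF, 20–35 °C, degassed, dark; then cold dilute HCl to pH 2 and extraction with n-BuOH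
Reagents that add atoms: none
Why: Double Suzuki–Miyaura coupling forms the C10–C11 and C10'–C11' single bonds with retention of both alkene geometries, tolerates the free hydroxyls and sulfate anions, and the final protonation gives the acid form drawn.

## Compound list

1 | 2,4,4-trimethylcyclohex-2-en-1-one | CC1=CC(C)(C)CCC1=O | starting material
2 | N'-[(1E)-2,4,4-trimethylcyclohex-2-en-1-ylidene]-4-methylbenzenesulfonohydrazide | CC1=CC(C)(C)CC/C1=N\NS(=O)(=O)c1ccc(C)cc1 | intermediate
3 | (4,4,6-trimethylcyclohexa-1,5-dien-1-yl)lithium | [Li]C1=CCC(C)(C)C=C1C | intermediate (not isolated)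
4 | 2,6,6-trimethylcyclohexa-1,3-diene | CC1=CC(C)(C)CC=C1 | intermediate
5 | ethyl glyoxylate | CCOC(=O)C=O | starting material
6 | ethyl (1R,3S,4S)-5,8,8-trimethyl-2-oxabicyclo[2.2.2]oct-5-ene-3-carboxylate | CCOC(=O)[C@@H]1[C@@H]2C(C)=C[C@H](O1)CC2(C)C | intermediate
7 | (1R,3S,4S)-5,8,8-trimethyl-2-oxabicyclo[2.2.2]oct-5-ene-3-carboxylic acid | OC(=O)[C@@H]1[C@@H]2C(C)=C[C@H](O1)CC2(C)C | intermediate
8 | dilithium (1R,4S)-3-peroxido-5,8,8-trimethyl-2-oxabicyclo[2.2.2]oct-5-ene-3-carboxylate (C3 not assigned) | [Li+].[Li+].[O-]OC1(C([O-])=O)[C@@H]2C(C)=C[C@H](O1)CC2(C)C | intermediate (not isolated)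
9 | (1R,4S)-5,8,8-trimethyl-2-oxabicyclo[2.2.2]oct-5-en-3-one | O=C1[C@@H]2C(C)=C[C@H](O1)CC2(C)C | intermediate
10 | (1R,4R,5S,6S)-6-boranyl-5,8,8-trimethyl-2-oxabicyclo[2.2.2]octan-3-one (boron on the face of the lactone bridge) | O=C1[C@@H]2[C@@H](C)[C@H](B)[C@H](O1)CC2(C)C | intermediate (not isolated)
11 | (1R,4R,5R,6S)-6-hydroxy-5,8,8-trimethyl-2-oxabicyclo[2.2.2]octan-3-one | O=C1[C@@H]2[C@@H](C)[C@H](O)[C@H](O1)CC2(C)C | intermediate
12 | (1R,4R,5R,6S)-5,8,8-trimethyl-6-[(triethylsilyl)oxy]-2-oxabicyclo[2.2.2]octan-3-one | O=C1[C@@H]2[C@@H](C)[C@H](O[Si](CC)(CC)CC)[C@H](O1)CC2(C)C | intermediate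
13 | (1R,4R,5R,6S)-5,8,8-trimethyl-6-[(triethylsilyl)oxy]-2-oxabicyclo[2.2.2]octan-3-ol (C3 epimers) | OC1[C@@H]2[C@@H](C)[C@H](O[Si](CC)(CC)CC)[C@H](O1)CC2(C)C | intermediate
14 | 1-(triphenylphosphoranylidene)propan-2-one | CC(=O)C=P(c1ccccc1)(c1ccccc1)c1ccccc1 | starting material
15 | (3E)-4-[(1R,4R,5S,6R)-4-hydroxy-2,2,6-trimethyl-5-[(triethylsilyl)oxy]cyclohexyl]but-3-en-2-one | CC(=O)/C=C/[C@@H]1[C@@H](C)[C@H](O[Si](CC)(CC)CC)[C@H](O)CC1(C)C | intermediate
16 | (3E)-4-[(1R,4R,5S,6R)-4-[(tert-butyldimethylsilyl)oxy]-2,2,6-trimethyl-5-[(triethylsilyl)oxy]cyclohexyl]but-3-en-2-one | CC(=O)/C=C/[C@@H]1[C@@H](C)[C@H](O[Si](CC)(CC)CC)[C@H](O[Si](C)(C)C(C)(C)C)CC1(C)C | intermediate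
17 | diethyl (3E)-4-[(1R,4R,5S,6R)-4-[(tert-butyldimethylsilyl)oxy]-2,2,6-trimethyl-5-[(triethylsilyl)oxy]cyclohexyl]buta-1,3-dien-2-yl phosphate | C=C(OP(=O)(OCC)OCC)/C=C/[C@@H]1[C@@H](C)[C@H](O[Si](CC)(CC)CC)[C@H](O[Si](C)(C)C(C)(C)C)CC1(C)C | intermediate (not isolated)
18 | (1E)-1-[(1R,4R,5S,6R)-4-[(tert-butyldimethylsilyl)oxy]-2,2,6-trimethyl-5-[(triethylsilyl)oxy]cyclohexyl]but-1-en-3-yne | C#C/C=C/[C@@H]1[C@@H](C)[C@H](O[Si](CC)(CC)CC)[C@H](O[Si](C)(C)C(C)(C)C)CC1(C)C | intermediate
19 | dimethyl[(1E,3E)-2-methyl-4-[(1R,4R,5S,6R)-4-[(tert-butyldimethylsilyl)oxy]-2,2,6-trimethyl-5-[(triethylsilyl)oxy]cyclohexyl]buta-1,3-dien-1-yl]alumane | C[Al](C)/C=C(C)/C=C/[C@@H]1[C@@H](C)[C@H](O[Si](CC)(CC)CC)[C@H](O[Si](C)(C)C(C)(C)C)CC1(C)C | intermediate (not isolated)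
20 | (1E,3E)-1-iodo-2-methyl-4-[(1R,4R,5S,6R)-4-[(tert-butyldimethylsilyl)oxy]-2,2,6-trimethyl-5-[(triethylsilyl)oxy]cyclohexyl]buta-1,3-diene | I/C=C(C)/C=C/[C@@H]1[C@@H](C)[C@H](O[Si](CC)(CC)CC)[C@H](O[Si](C)(C)C(C)(C)C)CC1(C)C | intermediate
21 | (1E,3E)-1-iodo-2-methyl-4-[(1R,4R,5S,6R)-4-[(tert-butyldimethylsilyl)oxy]-5-hydroxy-2,2,6-trimethylcyclohexyl]buta-1,3-diene | I/C=C(C)/C=C/[C@@H]1[C@@H](C)[C@H](O)[C@H](O[Si](C)(C)C(C)(C)C)CC1(C)C | intermediate
22 | pyridinium (1S,2R,3R,6R)-6-[(tert-butyldimethylsilyl)oxy]-3-[(1E,3E)-4-iodo-3-methylbuta-1,3-dien-1-yl]-2,4,4-trimethylcyclohexyl sulfate | I/C=C(C)/C=C/[C@@H]1[C@@H](C)[C@H](OS(=O)(=O)[O-])[C@H](O[Si](C)(C)C(C)(C)C)CC1(C)C.c1cc[nH+]cc1 | intermediate (not isolated)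
23 | tetrabutylammonium (1S,2R,3R,6R)-6-[(tert-butyldimethylsilyl)oxy]-3-[(1E,3E)-4-iodo-3-methylbuta-1,3-dien-1-yl]-2,4,4-trimethylcyclohexyl sulfate | I/C=C(C)/C=C/[C@@H]1[C@@H](C)[C@H](OS(=O)(=O)[O-])[C@H](O[Si](C)(C)C(C)(C)C)CC1(C)C.CCCC[N+](CCCC)(CCCC)CCCC | intermediate
24 | tetrabutylammonium (1S,2R,3R,6R)-6-hydroxy-3-[(1E,3E)-4-iodo-3-methylbuta-1,3-dien-1-yl]-2,4,4-trimethylcyclohexyl sulfate | I/C=C(C)/C=C/[C@@H]1[C@@H](C)[C@H](OS(=O)(=O)[O-])[C@H](O)CC1(C)C.CCCC[N+](CCCC)(CCCC)CCCC | intermediate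
25 | (2E,4E,6E)-2,7-dimethylocta-2,4,6-trienedial | O=C/C(C)=C/C=C/C=C(C)/C=O | starting material
26 | 2,2'-[(1E,3E,5E,7E,9E)-3,8-dimethyldeca-1,3,5,7,9-pentaene-1,10-diyl]bis(4,4,5,5-tetramethyl-1,3,2-dioxaborolane) | CC1(C)OB(OC1(C)C)/C=C/C(C)=C/C=C/C=C(C)/C=C/B1OC(C)(C)C(C)(C)O1 | intermediate
27 | bis(tetrabutylammonium) salt of 28 | CC(/C=C/C=C(C)/C=C/[C@@H]1[C@@H](C)[C@H](OS(=O)(=O)[O-])[C@H](O)CC1(C)C)=C\C=C\C=C(C)\C=C\C=C(C)\C=C\[C@@H]1[C@@H](C)[C@H](OS(=O)(=O)[O-])[C@H](O)CC1(C)C.CCCC[N+](CCCC)(CCCC)CCCC.CCCC[N+](CCCC)(CCCC)CCCC | intermediate (not isolated)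
28 | (3R,3'R,4S,4'S,5R,5'R,6R,6'R)-5,6,5',6'-tetrahydro-β,β-carotene-3,3',4,4'-tetrol 4,4'-bis(hydrogen sulfate) | CC(/C=C/C=C(C)/C=C/[C@@H]1[C@@H](C)[C@H](OS(=O)(=O)O)[C@H](O)CC1(C)C)=C\C=C\C=C(C)\C=C\C=C(C)\C=C\[C@@H]1[C@@H](C)[C@H](OS(=O)(=O)O)[C@H](O)CC1(C)C | target

## Step count and risks

Total step count: 17. Longest linear sequence: 16 steps (steps 1 to 15, then step 17, from 1 to 28); step 16 is a one-step branch.

**Step 3.** The formyl carbon has to bond at the diene terminus next to the quaternary carbon. A more stepwise path through the tertiary allyl cation can leak to the carbonyl-ene product by proton loss from the C5 methyl, and a looser transition state would erode face selectivity. Fallback: from 4 and 5, the cycloaddition would be run without any Lewis acid under high pressure (about 10 kbar, CH2Cl2, 20–50 °C), which removes the cationic ene channel and keeps the endo preference, to give the racemic ester F1. Saponification would give the racemic acid F2. Crystallisation with 1-phenylethylamine (as a single enantiomer, whichever gives the less soluble salt with the wanted acid) would give the 1-phenylethylammonium salt of the (1R,3S,4S) acid F3, and cold acidification returns to the route at 7.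

**Step 5.** The dianion may form incompletely, because the C7–H lies beside a C1 methyl, and the strained lactone may be attacked by the basic peroxide species before quench. Fallback: from 7, two-electron oxidative decarboxylation with Pb(OAc)4 and pyridine in benzene would give the anomeric acetate F4. Neutral deacetylation with Bu3SnOMe would give the lactol F5, which must be kept cold and unpurified because its open hydroxy-aldehyde form can slip into conjugation. Oxidation with catalytic TEMPO and PhI(OAc)2 then comes back to the route at 9.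

**Step 6.** The organoborane may lose boron by syn β-elimination toward the lactone oxygen (ring opening), borane may reduce the strained lactone, or addition may occur on the face of the gem-dimethyl bridge. Fallback: from 9, epoxidation with mCPBA and NaHCO3 on the lactone face would give the epoxide F6. TMSOTf with 2,6-lutidine and then DBU would open it to the exocyclic-methylene allylic silyl ether F7, and mild aqueous acid would give the allylic alcohol F8. Hydroxyl-directed hydrogenation with [Ir(cod)(PCy3)(py)]PF6 and H2 would then deliver hydrogen to C5 from the face of the C4–OH and come back to the route at 11.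

## Further compounds

F1 | step 3 | racemic ethyl (1R*,3S*,4S*)-5,8,8-trimethyl-2-oxabicyclo[2.2.2]oct-5-ene-3-carboxylate | CCOC(=O)[C@@H]1[C@@H]2C(C)=C[C@H](O1)CC2(C)C.CCOC(=O)[C@H]1[C@H]2C(C)=C[C@@H](O1)CC2(C)C
F2 | step 3 | racemic (1R*,3S*,4S*)-5,8,8-trimethyl-2-oxabicyclo[2.2.2]oct-5-ene-3-carboxylic acid | OC(=O)[C@@H]1[C@@H]2C(C)=C[C@H](O1)CC2(C)C.OC(=O)[C@H]1[C@H]2C(C)=C[C@@H](O1)CC2(C)C
F3 | step 3 | 1-phenylethylammonium (1R,3S,4S)-5,8,8-trimethyl-2-oxabicyclo[2.2.2]oct-5-ene-3-carboxylate (the structure does not show the hand of the amine) | [O-]C(=O)[C@@H]1[C@@H]2C(C)=C[C@H](O1)CC2(C)C.CC([NH3+])c1ccccc1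
F4 | step 5 | (1R,4S)-5,8,8-trimethyl-2-oxabicyclo[2.2.2]oct-5-en-3-yl acetate (C3 epimers) | CC(=O)OC1[C@@H]2C(C)=C[C@H](O1)CC2(C)C
F5 | step 5 | (1R,4S)-5,8,8-trimethyl-2-oxabicyclo[2.2.2]oct-5-en-3-ol (C3 epimers, with its open hydroxy-aldehyde form) | OC1[C@@H]2C(C)=C[C@H](O1)CC2(C)C
F6 | step 6 | 5,6-epoxide of 9 on the face of the lactone bridge | O=C1[C@@H]2[C@]3(C)O[C@@H]3[C@H](O1)CC2(C)C
F7 | step 6 | (1R,4S,6S)-8,8-dimethyl-5-methylidene-6-[(trimethylsilyl)oxy]-2-oxabicyclo[2.2.2]octan-3-one | O=C1[C@@H]2C(=C)[C@H](O[Si](C)(C)C)[C@H](O1)CC2(C)C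
F8 | step 6 | (1R,4S,6S)-6-hydroxy-8,8-dimethyl-5-methylidene-2-oxabicyclo[2.2.2]octan-3-one | O=C1[C@@H]2C(=C)[C@H](O)[C@H](O1)CC2(C)C
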